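**Retrosynthetic overview**

The strategy rests on the depside ester. Its carbonyl carbon sits on C1 of ring A between the C2 oxygen and the C6 propyl group. Ring A (O on C2 and C4, alkyl on C6, acyl on C1) is the aromatised form of a 3,5,7-trioxodecanoyl chain, so the hindered C(=O)–O bond can be made while ring A is still an open chain.
Disconnections: benzyl and methyl groups off; ring A C1–C6 bond (chain C2–C7) back to an aryl 3,5,7-trioxodecanoate; ester C–O bond back to an acylketene plus the 4-OH of a protected olivetolate; acylketene masked as a diketo-dioxinone, built by two Claisen acylations of 2,2,6-trimethyl-1,3-dioxin-4-one (acetyl, then butanoyl).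
Ring order: ring B is bought as olivetol, then carboxylated and protected; the dioxinone ring is a bought, sacrificial carrier; ring A is closed last, on the finished ester.

Key step: step 9

Remark: the target SMILES contains no stereocentre, stereoaxis or configured double bond. The compound is achiral, so the request for a single enantiomer needs no measure.

**Route**

Step 1
Reactants: 1 2,2,6-trimethyl-4H-1,3-dioxin-4-one; 2 acetyl chloride
Product: 3 2,2-dimethyl-6-(2-oxopropyl)-4H-1,3-dioxin-4-one
Conditions: 1 (2 equiv), LiHMDS (2 equiv), THF, −78 °C; 2 (1 equiv), −78 → −20 °C; 1 M HCl quench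
Reagents that add atoms: none
Why: Vinylogous Claisen-type C-acylation, in which the lithium dienolate of 1 reacts with the acyl chloride at the former 6-methyl carbon and the surplus dienolate absorbs the acidic proton of 3, an established preparation of this keto-dioxinone.

Step 2
Reactants: 4 butanoyl chloride
Product: 5 N-methoxy-N-methylbutanamide
Conditions: MeNH(OMe)·HCl, K2CO3, CH2Cl2/H2O, 0 °C → rt
Reagents that add atoms: N,O-dimethylhydroxylamine hydrochloride, CNOC.Cl
Why: Schotten–Baumann N-acylation gives the Weinreb amide, chosen because its chelated tetrahedral adduct lasts until the quench and so suppresses over-addition and proton exchange in step 3.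

Step 3
Reactants: 3 2,2-dimethyl-6-(2-oxopropyl)-4H-1,3-dioxin-4-one; 5 N-methoxy-N-methylbutanamide
Product: 6 6-(2,4-dioxoheptyl)-2,2-dimethyl-4H-1,3-dioxin-4-one
Conditions: LDA (2.2 equiv), THF, −78 °C; 5 (1 equiv), −78 → −20 °C; 1 M HCl quench
Reagents that add atoms: none
Why: Crossed Claisen condensation of a dicarbonyl dianion, in which the last-formed terminal CH2 carbanion is the most nucleophilic site and attacks the Weinreb amide, and the 1,3-diketone is released only on acidic quench.

Step 4
Reactants: 7 olivetol (5-pentylbenzene-1,3-diol)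
Product: 8 olivetolic acid (2,4-dihydroxy-6-pentylbenzoic acid)
Conditions: MeOMgOCO2Me (2 M in DMF, excess), 120 °C, N2; then ice-cold 2 M HCl
Reagents that add atoms: methyl magnesium carbonate, COC(=O)O[Mg]OC
Why: Kolbe–Schmitt-type ortho-carboxylation, in which the magnesium phenoxide delivers CO2 to the ring carbon ortho to one hydroxyl and para to the other and the magnesium salicylate chelate holds the labile acid until cold acidification, a reaction type established for 5-alkylresorcinols.

Step 5
Reactants: 8 olivetolic acid
Product: 9 benzyl 2,4-dihydroxy-6-pentylbenzoate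
Conditions: BnBr (1.05 equiv), KHCO3 (1.1 equiv), DMF, rt
Reagents that add atoms: benzyl bromide, BrCc1ccccc1
Why: SN2 O-alkylation of the carboxylate, since hydrogen carbonate deprotonates only the acid so both phenols stay free, and room temperature avoids decarboxylation.

Step 6
Reactants: 9 benzyl 2,4-dihydroxy-6-pentylbenzoate
Product: 10 benzyl 4-(allyloxy)-2-hydroxy-6-pentylbenzoate
Conditions: allyl bromide (1.05 equiv), K2CO3 (1.1 equiv), acetone, rt → 40 °C
Reagents that add atoms: allyl bromide, C=CCBr
Why: Williamson etherification that selects the 4-OH, because the 2-OH is hydrogen-bonded to the ester carbonyl and is therefore less acidic and less nucleophilic.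

Step 7
Reactants: 10 benzyl 4-(allyloxy)-2-hydroxy-6-pentylbenzoate
Product: 11 benzyl 4-(allyloxy)-2-(benzyloxy)-6-pentylbenzoate
Conditions: BnBr (1.5 equiv), K2CO3 (2 equiv), DMF, 60 °C
Reagents that add atoms: benzyl bromide, BrCc1ccccc1
Why: Williamson etherification in a polar aprotic solvent with heat and excess halide breaks the chelate and benzylates the only remaining hydroxyl, far below the temperature at which an aryl allyl ether undergoes Claisen rearrangement.

Step 8
Reactants: 11 benzyl 4-(allyloxy)-2-(benzyloxy)-6-pentylbenzoate
Product: 12 benzyl 2-(benzyloxy)-4-hydroxy-6-pentylbenzoate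
Conditions: Pd(PPh3)4 (5 mol %), morpholine (5 equiv), THF, rt
Reagents that add atoms: none
Why: Tsuji–Trost deallylation, in which Pd(0) ionises only the allyl aryl ether and morpholine traps the π-allyl fragment, while the benzyl ether and the hindered benzyl ester are inert.

Step 9
Reactants: 6 6-(2,4-dioxoheptyl)-2,2-dimethyl-4H-1,3-dioxin-4-one; 12 benzyl 2-(benzyloxy)-4-hydroxy-6-pentylbenzoate
Product: 16 benzyl 2-(benzyloxy)-4-[(2,4-dihydroxy-6-propylbenzoyl)oxy]-6-pentylbenzoate, via acylketene 13 (not isolated), via aryl triketo ester 14 (not isolated), via cyclic aldol 15 (not isolated)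
Conditions: 6 (1.3 equiv) added slowly to 12 in PhMe, 110 °C, short hold; cool to 0 °C; Et3N, 0 °C → rt; dilute HCl work-up
Reagents that add atoms: none
Why: At 110 °C the dioxinone of 6 loses acetone by retro-hetero-Diels–Alder reaction to give acylketene 13, whose sp carbon is attacked by the only free hydroxyl of 12 (the 4-OH, flanked by two ring hydrogens) to give triketo ester 14, so the ester bond exists before either ortho substituent does. Triethylamine then reversibly enolises the methylenes of 14, and the C2 carbon (between ester and C3 ketone) adds to the C7 ketone in an allowed 6-exo-trig aldol closure (the enolate can be drawn as enolexo through the ester or enolendo through C3, both permitted for six-membered rings) to give carbinol 15, which loses water and tautomerises at its two remaining ring ketones to the benzene ring A of 16. The closest known reaction types are the thermolysis of diketo-dioxinones with alcohol capture and aldol aromatisation to resorcylates, and the acetoacetylation of phenols by acylketenes released from dioxinones. The two sp3 centres of 15 are transient and are erased on aromatisation, so no stereocontrol is needed. The selectivity required is C2-to-C7 aldol closure over three ways of losing the aryloxy group: attack of the C5 enol oxygen on C1 (pyranone formation), Claisen attack of C6 on C1 (phloroglucinol fold), and reversion to 13. Slow addition of 6 into hot 12, short heating, and a weak non-nucleophilic amine in an aprotic medium free of alkoxide and chelating metal favour the aldol path, whose dehydration is irreversible, while the benzyl groups on the 2-OH and the acid of 12 fix the acylation site.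

Step 10
Reactants: 16 benzyl 2-(benzyloxy)-4-[(2,4-dihydroxy-6-propylbenzoyl)oxy]-6-pentylbenzoate
Product: 17 benzyl 2-(benzyloxy)-4-[(2,4-dimethoxy-6-propylbenzoyl)oxy]-6-pentylbenzoate
Conditions: MeI (6 equiv), K2CO3 (4 equiv), dry acetone, 45 °C
Reagents that add atoms: methyl iodide, CI
Why: Double Williamson methylation in which a large excess of the small electrophile in a dry, weakly polar medium etherifies the free 4-OH quickly and the chelated 2-OH more slowly, while no nucleophile able to cleave the aryl ester is present.

Step 11
Reactants: 17 benzyl 2-(benzyloxy)-4-[(2,4-dimethoxy-6-propylbenzoyl)oxy]-6-pentylbenzoate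
Product: 18 4-[(2,4-dimethoxy-6-propylbenzoyl)oxy]-2-hydroxy-6-pentylbenzoic acid (target CNP0324837.0)
Conditions: H2 (1 atm), 10% Pd/C, EtOAc, rt
Reagents that add atoms: none
Why: Catalytic hydrogenolysis cleaves both benzylic C–O bonds under neutral conditions at room temperature, which leaves the aryl ester and methyl ethers untouched and avoids decarboxylation of the liberated salicylic-type acid.

**Compound list**

1 | 2,2,6-trimethyl-4H-1,3-dioxin-4-one | CC1=CC(=O)OC(C)(C)O1 | starting material
2 | acetyl chloride | CC(Cl)=O | starting material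
3 | 2,2-dimethyl-6-(2-oxopropyl)-4H-1,3-dioxin-4-one | CC(=O)CC1=CC(=O)OC(C)(C)O1 | intermediate
4 | butanoyl chloride | CCCC(Cl)=O | starting material
5 | N-methoxy-N-methylbutanamide | CCCC(=O)N(C)OC | intermediate
6 | 6-(2,4-dioxoheptyl)-2,2-dimethyl-4H-1,3-dioxin-4-one | CCCC(=O)CC(=O)CC1=CC(=O)OC(C)(C)O1 | intermediate
7 | olivetol (5-pentylbenzene-1,3-diol) | CCCCCc1cc(O)cc(O)c1 | starting material
8 | olivetolic acid (2,4-dihydroxy-6-pentylbenzoic acid) | CCCCCc1cc(O)cc(O)c1C(=O)O | intermediate
9 | benzyl 2,4-dihydroxy-6-pentylbenzoate | CCCCCc1cc(O)cc(O)c1C(=O)OCc1ccccc1 | intermediate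
10 | benzyl 4-(allyloxy)-2-hydroxy-6-pentylbenzoate | CCCCCc1cc(OCC=C)cc(O)c1C(=O)OCc1ccccc1 | intermediate
11 | benzyl 4-(allyloxy)-2-(benzyloxy)-6-pentylbenzoate | CCCCCc1cc(OCC=C)cc(OCc2ccccc2)c1C(=O)OCc1ccccc1 | intermediate
12 | benzyl 2-(benzyloxy)-4-hydroxy-6-pentylbenzoate | CCCCCc1cc(O)cc(OCc2ccccc2)c1C(=O)OCc1ccccc1 | intermediate
13 | dec-1-ene-1,3,5,7-tetrone (diketo-acylketene, not isolated) | CCCC(=O)CC(=O)CC(=O)C=C=O | intermediate
14 | benzyl 2-(benzyloxy)-6-pentyl-4-[(3,5,7-trioxodecanoyl)oxy]benzoate (not isolated) | CCCC(=O)CC(=O)CC(=O)CC(=O)Oc1cc(CCCCC)c(C(=O)OCc2ccccc2)c(OCc2ccccc2)c1 | intermediate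
15 | benzyl 2-(benzyloxy)-4-[(2-hydroxy-4,6-dioxo-2-propylcyclohexane-1-carbonyl)oxy]-6-pentylbenzoate (not isolated; transient stereoisomer mixture, both centres erased on aromatisation) | CCCC1(O)CC(=O)CC(=O)C1C(=O)Oc1cc(CCCCC)c(C(=O)OCc2ccccc2)c(OCc2ccccc2)c1 | intermediate
16 | benzyl 2-(benzyloxy)-4-[(2,4-dihydroxy-6-propylbenzoyl)oxy]-6-pentylbenzoate | CCCc1cc(O)cc(O)c1C(=O)Oc1cc(CCCCC)c(C(=O)OCc2ccccc2)c(OCc2ccccc2)c1 | intermediate
17 | benzyl 2-(benzyloxy)-4-[(2,4-dimethoxy-6-propylbenzoyl)oxy]-6-pentylbenzoate | CCCc1cc(OC)cc(OC)c1C(=O)Oc1cc(CCCCC)c(C(=O)OCc2ccccc2)c(OCc2ccccc2)c1 | intermediate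
18 | 4-[(2,4-dimethoxy-6-propylbenzoyl)oxy]-2-hydroxy-6-pentylbenzoic acid | CCCCCc1cc(OC(=O)c2c(CCC)cc(OC)cc2OC)cc(O)c1C(=O)O | target

**Step count**

Total step count: 11.
Longest linear sequence: 8 steps (7 → 8 → 9 → 10 → 11 → 12 → 16 → 17 → 18). The dioxinone branch joins at step 9 after two linear steps plus the amide preparation.

**Steps most likely to fail**

First, step 9.
- The aryloxy group is a better leaving group than the alkoxy groups usually carried through this cascade. It may be lost again after capture by thermal or base-induced reversion to the ketene, by lactonisation of the C5 enol onto C1, or by Claisen-type attack of C6 on C1.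
- Sluggish capture by the electron-poor phenol would also let the ketene consume itself.
- The fallback sets out from 6 and 12 and comes back at 17, so it bypasses step 10 as well.
- Compound 6 is heated in toluene with methanol, the established alcohol capture. This gives, through 13, methyl 3,5,7-trioxodecanoate F1.
- Cs2CO3 in methanol closes F1 to methyl 2-hydroxy-4,6-dioxo-2-propylcyclohexane-1-carboxylate F2. Acidification with methanolic HCl aromatises it to methyl 2,4-dihydroxy-6-propylbenzoate F3.
- MeI and K2CO3 in acetone give methyl 2,4-dimethoxy-6-propylbenzoate F4. KOH in aqueous DMSO at 100 °C then gives 2,4-dimethoxy-6-propylbenzoic acid F5.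
- Trifluoroacetic anhydride in toluene at room temperature converts F5 into 2,4-dimethoxy-6-propylbenzoic trifluoroacetic anhydride F6.
- F6 reacts through an acylium-like species that tolerates two ortho substituents, and it acylates the 4-OH of 12 to give 17.

Second, step 3.
- Proton transfer from the enolisable amide or from the product to the dianion could stall the reaction. Reaction through the internal carbon is possible, and the sensitive diketo-dioxinone may cyclise prematurely during quench and purification. Any of these could erode the step.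
- The fallback sets out from 1 and 4 and comes back at 6. It replaces the dianion by soft enolisation of a malonate-type carrier.
- Commercial mono-allyl malonate with oxalyl chloride and catalytic DMF gives allyl 3-chloro-3-oxopropanoate F7.
- F7 acylates the lithium dienolate of 1 (LiHMDS, THF, −78 °C) to give allyl 4-(2,2-dimethyl-4-oxo-4H-1,3-dioxin-6-yl)-3-oxobutanoate F8.
- MgCl2 and pyridine in CH2Cl2 at 0 °C, followed by 4, give allyl 2-butanoyl-4-(2,2-dimethyl-4-oxo-4H-1,3-dioxin-6-yl)-3-oxobutanoate F9 by C-acylation of the magnesium enolate.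
- Pd(PPh3)4 and morpholine remove the allyl group. The free 2-butanoyl-4-(2,2-dimethyl-4-oxo-4H-1,3-dioxin-6-yl)-3-oxobutanoic acid F10 decarboxylates at room temperature to give 6.

Third, step 10.
- Slow etherification of the chelated 2-OH leaves a long-lived ortho-phenoxide beside the aryl ester.
- This opens the way to Smiles-type aryl migration onto ring B C4, which is activated by the para benzyl ester. It also allows cleavage of the depside bond by adventitious water.
- The fallback sets out from 16 and comes back at 17 in two stages, neither of which uses metal carbonate.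
- Trimethylsilyldiazomethane in toluene/methanol at 0 °C methylates only the acidic, unchelated 4-OH. This gives benzyl 2-(benzyloxy)-4-[(2-hydroxy-4-methoxy-6-propylbenzoyl)oxy]-6-pentylbenzoate F11.
- Mitsunobu etherification of the remaining 2-OH (MeOH, PPh3, DIAD, THF, 0 °C → rt) then gives 17.
- If this also fails, the fallback given for step 9 delivers 17 with both methyl ethers installed before the ester is made.

**Further compounds**

F1 | step 9 | methyl 3,5,7-trioxodecanoate | CCCC(=O)CC(=O)CC(=O)CC(=O)OC
F2 | step 9 | methyl 2-hydroxy-4,6-dioxo-2-propylcyclohexane-1-carboxylate | CCCC1(O)CC(=O)CC(=O)C1C(=O)OC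
F3 | step 9 | methyl 2,4-dihydroxy-6-propylbenzoate | CCCc1cc(O)cc(O)c1C(=O)OC
F4 | step 9 | methyl 2,4-dimethoxy-6-propylbenzoate | CCCc1cc(OC)cc(OC)c1C(=O)OC
F5 | step 9 | 2,4-dimethoxy-6-propylbenzoic acid | CCCc1cc(OC)cc(OC)c1C(=O)O
F6 | step 9 | 2,4-dimethoxy-6-propylbenzoic trifluoroacetic anhydride | CCCc1cc(OC)cc(OC)c1C(=O)OC(=O)C(F)(F)F
F7 | step 3 | allyl 3-chloro-3-oxopropanoate | C=CCOC(=O)CC(=O)Cl
F8 | step 3 | allyl 4-(2,2-dimethyl-4-oxo-4H-1,3-dioxin-6-yl)-3-oxobutanoate | C=CCOC(=O)CC(=O)CC1=CC(=O)OC(C)(C)O1
F9 | step 3 | allyl 2-butanoyl-4-(2,2-dimethyl-4-oxo-4H-1,3-dioxin-6-yl)-3-oxobutanoate | C=CCOC(=O)C(C(=O)CCC)C(=O)CC1=CC(=O)OC(C)(C)O1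
F10 | step 3 | 2-butanoyl-4-(2,2-dimethyl-4-oxo-4H-1,3-dioxin-6-yl)-3-oxobutanoic acid | OC(=O)C(C(=O)CCC)C(=O)CC1=CC(=O)OC(C)(C)O1
F11 | step 10 | benzyl 2-(benzyloxy)-4-[(2-hydroxy-4-methoxy-6-propylbenzoyl)oxy]-6-pentylbenzoate | CCCc1cc(OC)cc(O)c1C(=O)Oc1cc(CCCCC)c(C(=O)OCc2ccccc2)c(OCc2ccccc2)c1
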